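**Retrosynthetic overview**
1. Target 19 ← removal of two aryl TIPS ethers ← C7 carbinol set by chelation-controlled reduction of α-aroyl lactone 17 ← oxidation of aldol adduct 16.
2. Key C3–C7 bond: intermolecular aldol of the lithium enolate of (R)-β-arylmethyl-γ-butyrolactone 14 with O-TIPS-vanillin 2, which sets the 3,4-trans relationship.
3. Lactone 14 ← Evans alkylation of a 3-arylpropanoyl oxazolidinone with tert-butyl bromoacetate (sets C4), reductive auxiliary removal, lactonisation.
4. Arylpropanoic acid 6 ← Wittig olefination of 2, then hydrogenation/hydrogenolysis; both aryl units come from vanillin.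
5. Ring order: the γ-butyrolactone is the only ring built (step 6); both arenes are bought.

Assumption: C7 is the carbinol carbon (lignan numbering); TIPS = triisopropylsilyl, TIPSO = triisopropylsilyloxy; LDA, NaHMDS and ethereal Zn(BH4)2 are used as pre-made solutions.

The target is (3S,4R)-3-[(S)-hydroxy(4-hydroxy-3-methoxyphenyl)methyl]-4-(4-hydroxy-3-methoxybenzyl)oxolan-2-one: 3,4-trans, with C3/C7 syn.

**Step 1**
Reactants: 1 vanillin
Product: 2 3-methoxy-4-(TIPSO)benzaldehyde
Conditions: TIPSCl, imidazole, DMF, rt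
Reagents that add atoms: triisopropylsilyl chloride, CC(C)[Si](Cl)(C(C)C)C(C)C
Why: Imidazole-promoted O-silylation of the phenol gives a base-stable aryl TIPS ether that is later removed by fluoride without touching the benzylic carbinol.

**Step 2**
Reactants: 2 3-methoxy-4-(TIPSO)benzaldehyde; 3 benzyl (triphenylphosphoranylidene)acetate
Product: 4 benzyl (2E)-3-[3-methoxy-4-(TIPSO)phenyl]prop-2-enoate
Conditions: toluene, 80 °C
Reagents that add atoms: none
Why: Wittig olefination with a stabilised ylide gives the E-cinnamate cleanly; the alkene geometry is irrelevant because it is hydrogenated next.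

**Step 3**
Reactants: 4 benzyl (2E)-3-[3-methoxy-4-(TIPSO)phenyl]prop-2-enoate
Product: 6 3-[3-methoxy-4-(TIPSO)phenyl]propanoic acid, via saturated benzyl ester 5 (not isolated)
Conditions: H2 (1 atm), 10% Pd/C, EtOAc, rt
Reagents that add atoms: none
Why: Catalytic hydrogenation saturates the alkene and hydrogenolysis then cleaves the benzyl ester in the same pot, while the aryl silyl ether is inert.

**Step 4**
Reactants: 6 3-[3-methoxy-4-(TIPSO)phenyl]propanoic acid; 7 (4S)-4-benzyl-1,3-oxazolidin-2-one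
Product: 9 (4S)-4-benzyl-3-{3-[3-methoxy-4-(TIPSO)phenyl]propanoyl}-1,3-oxazolidin-2-one, via mixed pivalic anhydride 8 (not isolated)
Conditions: PivCl, Et3N, THF, −20 °C; then LiCl, 7, −20 °C → rt
Reagents that add atoms: none
Why: N-acylation of the auxiliary through the mixed pivalic anhydride is regioselective because the oxazolidinone attacks the unhindered arylpropanoyl carbonyl.

**Step 5**
Reactants: 9 (4S)-4-benzyl-3-{3-[3-methoxy-4-(TIPSO)phenyl]propanoyl}-1,3-oxazolidin-2-one; 10 tert-butyl bromoacetate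
Product: 12 tert-butyl (3R)-4-[(4S)-4-benzyl-2-oxo-1,3-oxazolidin-3-yl]-3-[3-methoxy-4-(TIPSO)benzyl]-4-oxobutanoate, via sodium Z-enolate 11 (not isolated)
Conditions: NaHMDS, THF, −78 °C; then 10, −78 → −40 °C
Reagents that add atoms: none
Why: Evans asymmetric alkylation, in which the chelated Z-enolate is alkylated on the face opposite the 4-benzyl group of the (S)-auxiliary, sets the (R) centre that becomes C4 of the lactone.

**Step 6**
Reactants: 12 tert-butyl (3R)-4-[(4S)-4-benzyl-2-oxo-1,3-oxazolidin-3-yl]-3-[3-methoxy-4-(TIPSO)benzyl]-4-oxobutanoate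
Product: 14 (4R)-4-[3-methoxy-4-(TIPSO)benzyl]oxolan-2-one, via hydroxy tert-butyl ester 13 (not isolated)
Conditions: LiBH4, H2O (1 equiv), Et2O/THF, 0 °C; then p-TsOH·H2O (cat.), toluene, 60 °C
Reagents that add atoms: none
Why: Chemoselective LiBH4 reduction of the exocyclic imide carbonyl releases the auxiliary and spares the tert-butyl ester, and acid-catalysed lactonisation of the γ-hydroxy ester then closes the ring without touching the stereocentre.

**Step 7**
Reactants: 14 (4R)-4-[3-methoxy-4-(TIPSO)benzyl]oxolan-2-one; 2 3-methoxy-4-(TIPSO)benzaldehyde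
Product: 16 (3S,4R)-3-{(RS)-hydroxy[3-methoxy-4-(TIPSO)phenyl]methyl}-4-[3-methoxy-4-(TIPSO)benzyl]oxolan-2-one as the C7-epimer mixture, via lithium lactone enolate 15 (not isolated)
Conditions: LDA, THF, −78 °C; then 2, −78 °C; AcOH quench at −78 °C
Reagents that add atoms: none
Why: Intermolecular aldol addition in which the lactone enolate is attacked anti to the C4 benzyl group fixes the 3,4-trans (3S) configuration, while C7 forms as an epimer mixture that steps 8–9 correct.

**Step 8**
Reactants: 16 aldol adduct (C7-epimer mixture)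
Product: 17 (3S,4R)-3-[3-methoxy-4-(TIPSO)benzoyl]-4-[3-methoxy-4-(TIPSO)benzyl]oxolan-2-one
Conditions: Dess–Martin periodinane, CH2Cl2, 0 °C → rt
Reagents that add atoms: none
Why: Dess–Martin oxidation of the benzylic β-hydroxy lactone converges both C7 epimers on one α-aroyl lactone, whose enolisable C3 rests in the thermodynamically preferred trans arrangement.

**Step 9**
Reactants: 17 (3S,4R)-3-[3-methoxy-4-(TIPSO)benzoyl]-4-[3-methoxy-4-(TIPSO)benzyl]oxolan-2-one
Product: 18 (3S,4R)-3-{(S)-hydroxy[3-methoxy-4-(TIPSO)phenyl]methyl}-4-[3-methoxy-4-(TIPSO)benzyl]oxolan-2-one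
Conditions: Zn(BH4)2, Et2O, −20 → 0 °C
Reagents that add atoms: none
Why: In this chelation-controlled (Oishi-type) reduction zinc bridges the ketone and lactone carbonyls and hydride enters from the C3–H side, away from the lactone ring and C4 substituent, which gives the syn (7S) carbinol.

**Step 10**
Reactants: 18 (3S,4R)-3-{(S)-hydroxy[3-methoxy-4-(TIPSO)phenyl]methyl}-4-[3-methoxy-4-(TIPSO)benzyl]oxolan-2-one
Product: 19 (3S,4R)-3-[(S)-hydroxy(4-hydroxy-3-methoxyphenyl)methyl]-4-(4-hydroxy-3-methoxybenzyl)oxolan-2-one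
Conditions: TBAF, AcOH (1:1.1), THF, 0 °C
Reagents that add atoms: none
Why: Fluoride-mediated desilylation of the two aryl silyl ethers is buffered with acetic acid so that no phenoxide or alkoxide builds up to trigger retro-aldol or quinone-methide elimination.

**Compound list**
1 | vanillin (4-hydroxy-3-methoxybenzaldehyde) | COc1cc(C=O)ccc1O | starting material
2 | 3-methoxy-4-(triisopropylsilyloxy)benzaldehyde | COc1cc(C=O)ccc1O[Si](C(C)C)(C(C)C)C(C)C | intermediate
3 | benzyl (triphenylphosphoranylidene)acetate | O=C(C=P(c1ccccc1)(c1ccccc1)c1ccccc1)OCc1ccccc1 | starting material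
4 | benzyl (2E)-3-[3-methoxy-4-(triisopropylsilyloxy)phenyl]prop-2-enoate | COc1cc(/C=C/C(=O)OCc2ccccc2)ccc1O[Si](C(C)C)(C(C)C)C(C)C | intermediate
5 | benzyl 3-[3-methoxy-4-(triisopropylsilyloxy)phenyl]propanoate (formed in situ) | COc1cc(CCC(=O)OCc2ccccc2)ccc1O[Si](C(C)C)(C(C)C)C(C)C | intermediate
6 | 3-[3-methoxy-4-(triisopropylsilyloxy)phenyl]propanoic acid | COc1cc(CCC(=O)O)ccc1O[Si](C(C)C)(C(C)C)C(C)C | intermediate
7 | (4S)-4-benzyl-1,3-oxazolidin-2-one | O=C1N[C@@H](Cc2ccccc2)CO1 | starting material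
8 | 3-[3-methoxy-4-(triisopropylsilyloxy)phenyl]propanoic pivalic anhydride (formed in situ) | COc1cc(CCC(=O)OC(=O)C(C)(C)C)ccc1O[Si](C(C)C)(C(C)C)C(C)C | intermediate
9 | (4S)-4-benzyl-3-{3-[3-methoxy-4-(triisopropylsilyloxy)phenyl]propanoyl}-1,3-oxazolidin-2-one | COc1cc(CCC(=O)N2[C@@H](Cc3ccccc3)COC2=O)ccc1O[Si](C(C)C)(C(C)C)C(C)C | intermediate
10 | tert-butyl bromoacetate | CC(C)(C)OC(=O)CBr | starting material
11 | sodium (Z)-enolate of 9 (formed in situ) | COc1cc(C/C=C(\[O-])N2[C@@H](Cc3ccccc3)COC2=O)ccc1O[Si](C(C)C)(C(C)C)C(C)C.[Na+] | intermediate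
12 | tert-butyl (3R)-4-[(4S)-4-benzyl-2-oxo-1,3-oxazolidin-3-yl]-3-[3-methoxy-4-(triisopropylsilyloxy)benzyl]-4-oxobutanoate | COc1cc(C[C@H](CC(=O)OC(C)(C)C)C(=O)N2[C@@H](Cc3ccccc3)COC2=O)ccc1O[Si](C(C)C)(C(C)C)C(C)C | intermediate
13 | tert-butyl (3R)-4-hydroxy-3-[3-methoxy-4-(triisopropylsilyloxy)benzyl]butanoate (formed in situ) | COc1cc(C[C@H](CC(=O)OC(C)(C)C)CO)ccc1O[Si](C(C)C)(C(C)C)C(C)C | intermediate
14 | (4R)-4-[3-methoxy-4-(triisopropylsilyloxy)benzyl]oxolan-2-one | COc1cc(C[C@H]2COC(=O)C2)ccc1O[Si](C(C)C)(C(C)C)C(C)C | intermediate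
15 | lithium (4R)-4-[3-methoxy-4-(triisopropylsilyloxy)benzyl]-4,5-dihydrofuran-2-olate (formed in situ) | COc1cc(C[C@H]2COC([O-])=C2)ccc1O[Si](C(C)C)(C(C)C)C(C)C.[Li+] | intermediate
16 | (3S,4R)-3-{(RS)-hydroxy[3-methoxy-4-(triisopropylsilyloxy)phenyl]methyl}-4-[3-methoxy-4-(triisopropylsilyloxy)benzyl]oxolan-2-one, mixture of C7 epimers | COc1cc(C[C@H]2COC(=O)[C@@H]2C(O)c2ccc(O[Si](C(C)C)(C(C)C)C(C)C)c(OC)c2)ccc1O[Si](C(C)C)(C(C)C)C(C)C | intermediate
17 | (3S,4R)-3-[3-methoxy-4-(triisopropylsilyloxy)benzoyl]-4-[3-methoxy-4-(triisopropylsilyloxy)benzyl]oxolan-2-one | COc1cc(C[C@H]2COC(=O)[C@@H]2C(=O)c2ccc(O[Si](C(C)C)(C(C)C)C(C)C)c(OC)c2)ccc1O[Si](C(C)C)(C(C)C)C(C)C | intermediate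
18 | (3S,4R)-3-{(S)-hydroxy[3-methoxy-4-(triisopropylsilyloxy)phenyl]methyl}-4-[3-methoxy-4-(triisopropylsilyloxy)benzyl]oxolan-2-one | COc1cc(C[C@H]2COC(=O)[C@@H]2[C@H](O)c2ccc(O[Si](C(C)C)(C(C)C)C(C)C)c(OC)c2)ccc1O[Si](C(C)C)(C(C)C)C(C)C | intermediate
19 | (3S,4R)-3-[(S)-hydroxy(4-hydroxy-3-methoxyphenyl)methyl]-4-(4-hydroxy-3-methoxybenzyl)oxolan-2-one | COc1cc(C[C@H]2COC(=O)[C@@H]2[C@H](O)c2ccc(O)c(OC)c2)ccc1O | target

**Totals**
Total step count: 10.
Longest linear sequence: 10 steps (vanillin 1 → 19; aldehyde 2 is both the precursor of lactone 14 and the aldol partner).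

**Three steps most likely to fail**

Step 7 (aldol). Retro-aldol, incomplete conversion or erosion of the 3,4-trans selectivity could lower the yield. The fallback sets out from lactone 14 and comes back at ketone 17, replacing aldol plus oxidation by a Claisen-type C-acylation. Aldehyde 2 is oxidised (NaClO2, NaH2PO4, 2-methyl-2-butene, t-BuOH/H2O) to 3-methoxy-4-(triisopropylsilyloxy)benzoic acid F1. This is activated with carbonyldiimidazole to 1-[3-methoxy-4-(triisopropylsilyloxy)benzoyl]imidazole F2. The lithium enolate of 14 (2.1 equiv LiHMDS, THF, −78 °C) is then acylated with the acyl imidazole to give 17 directly, and the route continues with step 9.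

Step 9 (chelation-controlled reduction). The syn selectivity rests on the zinc chelate model and is not precedented here on this exact substrate; it may be only moderate. The fallback sets out from ketone 17 and comes back at 18, replacing substrate control by catalyst control. Noyori–Ikariya asymmetric transfer hydrogenation with RuCl(p-cymene)[(S,S)-TsDPEN] in HCO2H/Et3N is expected, by the usual aryl-ketone sense, to give the (S)-carbinol; the (R,R) catalyst serves as the check for a mismatched case. No new compound is made (F0). In addition, the 7S epimer already present in 16 is identical to 18 and can be collected by chromatography.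

Step 10 (desilylation). The free para-hydroxybenzylic β-hydroxy lactone could undergo retro-aldol or elimination if the fluoride medium is too basic. The fallback sets out from ketone 17 and comes back at target 19 by reversing the order of the last two operations. The silyl groups are removed at the ketone stage (TBAF/AcOH, THF, 0 °C), where no carbinol is present, giving (3S,4R)-3-(4-hydroxy-3-methoxybenzoyl)-4-(4-hydroxy-3-methoxybenzyl)oxolan-2-one F3. This is then reduced with excess Zn(BH4)2 in Et2O/THF under the same chelation control, so the last step is a near-neutral hydride reduction giving 19.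

**Further compounds**
F1 | step 7 | 3-methoxy-4-(triisopropylsilyloxy)benzoic acid | COc1cc(C(=O)O)ccc1O[Si](C(C)C)(C(C)C)C(C)C
F2 | step 7 | 1-[3-methoxy-4-(triisopropylsilyloxy)benzoyl]imidazole | COc1cc(C(=O)n2ccnc2)ccc1O[Si](C(C)C)(C(C)C)C(C)C
F0 | step 9 | none | none
F3 | step 10 | (3S,4R)-3-(4-hydroxy-3-methoxybenzoyl)-4-(4-hydroxy-3-methoxybenzyl)oxolan-2-one | COc1cc(C[C@H]2COC(=O)[C@@H]2C(=O)c2ccc(O)c(OC)c2)ccc1O
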